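## Retrosynthetic overview

1. The central C12–C12′ bond is made last by mixed Kolbe electrolysis of two bicyclic acetic acids that already carry the final acetate pattern (left: 3,10-diacetate, 10R; right: 3′-OH, 10′-acetate, 10′S).
2. Each perhydro-1-benzoxepine comes from one visible-light radical-cation cascade on an open-chain hydroxy dienal: the oxepane closes first (O–C7), then the cyclohexane (C6–C11).
3. Cascade substrates: the linalyl vinyl group becomes the enal (hydroformylation, dehydrogenation); C4–C5 is made by alkylating the trilithium salt of a glycidate-derived dihydroxy sulfone (one batch for both halves) with (E)-8-bromolinalyl acetate.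
4. Stereocentres: C10/C10′ are bought as (R)- and (S)-linalool, C3/C3′ as methyl (S)-glycidate; C6, C7 and C11 of each half are set in the cascade.

Assumption: each C15 half carries squalene-type locants (C2 = CMe2–O, C3 = CH–O, C6 = angular C–Me, C7 = ring-fusion CH–O, C10 = C(Me)OAc, C11 = ring CH, C12 = bridging CH2; primes for the 3-hydroxy half); "left" = 3-acetoxy half (10R), "right" = 3-hydroxy half (10S).

## Route

**Sulfone building block (used in both series)**

Step 1
Reactants: 1 methyl (2S)-oxirane-2-carboxylate (methyl (S)-glycidate)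
Product: 2 2-[(2S)-oxiran-2-yl]propan-2-ol
Conditions: MeMgBr (2.2 equiv), THF, −78 to −30 °C; then H2O
Reagents that add atoms: methylmagnesium bromide, C[Mg]Br
Why: Double Grignard addition to the ester is faster than epoxide opening at low temperature, and the bought stereocentre (later C3) is not touched.

Step 2
Reactants: 2 2-[(2S)-oxiran-2-yl]propan-2-ol
Product: 3 (2R)-3-methyl-1-(phenylsulfonyl)butane-2,3-diol
Conditions: PhSO2Na (1.5 equiv), AcOH (1 equiv), EtOH–H2O, 80 °C
Reagents that add atoms: sodium benzenesulfinate, [Na+].[O-]S(=O)c1ccccc1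
Why: SN2 opening of the terminal epoxide at CH2 by the sulfinate sulfur (S-alkylation) leaves the C–O bond of the stereocentre intact; the descriptor changes to R only through CIP priorities.

**Left bromide (10R)**

Step 3
Reactants: 4 (R)-(−)-linalool
Product: 5 (3R)-3,7-dimethylocta-1,6-dien-3-yl acetate
Conditions: Ac2O, Et3N, DMAP (cat.), CH2Cl2, 23 °C
Reagents that add atoms: acetic anhydride, CC(=O)OC(C)=O
Why: DMAP-catalysed acylation under basic conditions (no ionisation of the tertiary allylic centre) puts the C10 acetate on the bought 10R centre; no stereocentre is formed.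

Step 4
Reactants: 5 (3R)-3,7-dimethylocta-1,6-dien-3-yl acetate
Product: 6 (3R,6E)-8-hydroxy-3,7-dimethylocta-1,6-dien-3-yl acetate
Conditions: SeO2 (cat.), t-BuOOH, salicylic acid (cat.), CH2Cl2, 23 °C
Reagents that add atoms: tert-butyl hydroperoxide, CC(C)(C)OO
Why: Sharpless–Umbreit allylic oxidation (ene then [2,3] shift) hydroxylates only the E-methyl of the trisubstituted alkene, which fixes the E geometry of the later C6=C7 bond.

Step 5
Reactants: 6 (3R,6E)-8-hydroxy-3,7-dimethylocta-1,6-dien-3-yl acetate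
Product: 7 (3R,6E)-8-bromo-3,7-dimethylocta-1,6-dien-3-yl acetate
Conditions: CBr4, PPh3, CH2Cl2, −20 °C
Reagents that add atoms: carbon tetrabromide, BrC(Br)(Br)Br
Why: Appel bromination of the primary allylic alcohol proceeds by SN2 without allylic shift and leaves the tertiary acetate alone.

**Trilithium salt (one batch, shared by both series)**

Step 6
Reactants: 3 (2R)-3-methyl-1-(phenylsulfonyl)butane-2,3-diol
Product: 8 trilithium salt (O,O,C-trianion) of 3, kept as a cold THF solution
Conditions: n-BuLi (3.0 equiv), THF, −78 to −20 °C, 30 min; solution held at −78 °C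
Reagents that add atoms: n-butyllithium, [Li]CCCC
Why: Threefold deprotonation (both hydroxyls, then the α-sulfonyl C–H) as in the metalation stage of Julia-type couplings; the β-oxido group is too poor a leaving group to eliminate, the bought carbinol centre is untouched, and one batch is made when the allylic bromides of both series are in hand and is divided between steps 7 and 17.

**Left series (10R)**

Step 7
Reactants: 8 trilithium salt (O,O,C-trianion) of 3; 7 (3R,6E)-8-bromo-3,7-dimethylocta-1,6-dien-3-yl acetate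
Product: 9 (3R,6E,10R)-10,11-dihydroxy-3,7,11-trimethyl-9-(phenylsulfonyl)dodeca-1,6-dien-3-yl acetate (both C9 epimers)
Conditions: 8 (1.2 equiv, half of the THF solution from step 6), 7, THF, −78 to −40 °C; then H2O
Reagents that add atoms: none
Why: SN2 C-alkylation of the α-sulfonyl carbanion by the primary allylic bromide forms C4–C5 with the E alkene retained; the sulfonyl-bearing centre is removed in the next step.

Step 8
Reactants: 9 (3R,6E,10R)-10,11-dihydroxy-3,7,11-trimethyl-9-(phenylsulfonyl)dodeca-1,6-dien-3-yl acetate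
Product: 10 (3R,6E,10S)-10,11-dihydroxy-3,7,11-trimethyldodeca-1,6-dien-3-yl acetate
Conditions: Na(Hg) (6% Na), Na2HPO4, MeOH–THF, −20 °C
Reagents that add atoms: none
Why: Reductive desulfonylation by single-electron transfer; with a free β-hydroxyl there is no Julia elimination, and C3 (here C10, S) and C10 (here C3, R) are untouched.

Step 9
Reactants: 10 (3R,6E,10S)-10,11-dihydroxy-3,7,11-trimethyldodeca-1,6-dien-3-yl acetate
Product: 11 (3R,6E,10S)-11-hydroxy-3,7,11-trimethyldodeca-1,6-diene-3,10-diyl diacetate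
Conditions: Ac2O (1.2 equiv), pyridine, DMAP (cat.), CH2Cl2, 0 °C
Reagents that add atoms: acetic anhydride, CC(=O)OC(C)=O
Why: Chemoselective acylation of the secondary hydroxyl over the tertiary one blocks the competing 6-endo ether closure in the cascade and installs the final C3 acetate.

Step 10
Reactants: 11 (3R,6E,10S)-11-hydroxy-3,7,11-trimethyldodeca-1,6-diene-3,10-diyl diacetate
Product: 12 (4R,7E,11S)-4,11-diacetoxy-12-hydroxy-4,8,12-trimethyltridec-7-enal
Conditions: Rh(acac)(CO)2 (1 mol%), Xantphos, CO/H2 (1:1, 20 bar), toluene, 70 °C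
Reagents that add atoms: carbon monoxide, [C-]#[O+]
Why: Linear-selective rhodium hydroformylation touches only the monosubstituted alkene (branched insertion is blocked by quaternary C10, the trisubstituted alkene is inert); no stereocentre is formed.

Step 11
Reactants: 12 (4R,7E,11S)-4,11-diacetoxy-12-hydroxy-4,8,12-trimethyltridec-7-enal
Product: 13 (2E,4R,7E,11S)-4,11-diacetoxy-12-hydroxy-4,8,12-trimethyltrideca-2,7-dienal
Conditions: IBX (2.5 equiv), DMSO–toluene, 70 °C
Reagents that add atoms: none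
Why: IBX α,β-dehydrogenation of the aldehyde (Nicolaou) through its enol; next to quaternary C10 the new alkene can only be E.

Step 12
Reactants: 13 (2E,4R,7E,11S)-4,11-diacetoxy-12-hydroxy-4,8,12-trimethyltrideca-2,7-dienal
Product: 15 (3S,5aS,6S,7R,9aS)-2,2,5a,7-tetramethyl-6-(2-oxoethyl)decahydro-1-benzoxepine-3,7-diyl diacetate, via tertiary oxepanyl radical 14 (not isolated)
Conditions: 9-mesityl-10-methylacridinium tetrafluoroborate (5 mol%), PhSSPh (20 mol%), ClCH2CH2Cl (0.01 M), 450 nm LEDs, 23 °C, no base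
Reagents that add atoms: none
Why: Proposed new method: the excited acridinium oxidises only the electron-rich C6=C7 alkene to its radical cation, the tertiary C2 hydroxyl adds at the less substituted C7 (anti-Markovnikov, 7-endo; taken as reversible without base), and the tertiary C6 radical 14 is drained by an irreversible 6-exo Giese addition to the enal through a chair transition state with a trans-fused oxepane and an equatorial enal arm, so that the bought C3 acetoxy group (placed pseudo-equatorial on the oxepane in the working model, a point the conformational analysis does not settle) selects C7 (S), trans-fusion then gives C6 (S) and the chair gives C11 (S), with C10 (R) carried along with its acetoxy group axial; thiophenol from PhSSPh returns the hydrogen atom to the α-formyl radical and closes the redox-neutral cycle; the closest known reactions are the acridinium-catalysed anti-Markovnikov hydroetherification of alkenols, polar-radical-crossover cycloadditions and photoinduced-electron-transfer polyene cyclisations, none of which has been shown for a 7-endo/6-exo oxepane–cyclohexane bicyclisation ending on an enal.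

Step 13
Reactants: 15 (3S,5aS,6S,7R,9aS)-2,2,5a,7-tetramethyl-6-(2-oxoethyl)decahydro-1-benzoxepine-3,7-diyl diacetate
Product: 16 2-[(3S,5aS,6S,7R,9aS)-3,7-diacetoxy-2,2,5a,7-tetramethyldecahydro-1-benzoxepin-6-yl]acetic acid
Conditions: NaClO2, NaH2PO4, 2-methylbut-2-ene, t-BuOH–H2O, 0 to 23 °C
Reagents that add atoms: sodium chlorite, [Na+].[O-]Cl=O
Why: Pinnick oxidation under buffered conditions spares both acetates and the oxepane; no stereocentre is touched.

**Right series (10′S)**

Step 14
Reactants: 17 (S)-(+)-linalool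
Product: 18 (3S)-3,7-dimethylocta-1,6-dien-3-yl acetate
Conditions: Ac2O, Et3N, DMAP (cat.), CH2Cl2, 23 °C
Reagents that add atoms: acetic anhydride, CC(=O)OC(C)=O
Why: DMAP-catalysed acylation as in step 3 puts the C10′ acetate on the bought 10′S centre; any minor enantiomer in coriander-derived 17 later becomes a separable diastereomer.

Step 15
Reactants: 18 (3S)-3,7-dimethylocta-1,6-dien-3-yl acetate
Product: 19 (3S,6E)-8-hydroxy-3,7-dimethylocta-1,6-dien-3-yl acetate
Conditions: SeO2 (cat.), t-BuOOH, salicylic acid (cat.), CH2Cl2, 23 °C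
Reagents that add atoms: tert-butyl hydroperoxide, CC(C)(C)OO
Why: E-selective Sharpless–Umbreit allylic oxidation as in step 4.

Step 16
Reactants: 19 (3S,6E)-8-hydroxy-3,7-dimethylocta-1,6-dien-3-yl acetate
Product: 20 (3S,6E)-8-bromo-3,7-dimethylocta-1,6-dien-3-yl acetate
Conditions: CBr4, PPh3, CH2Cl2, −20 °C
Reagents that add atoms: carbon tetrabromide, BrC(Br)(Br)Br
Why: Appel bromination by SN2 as in step 5.

Step 17
Reactants: 8 trilithium salt (O,O,C-trianion) of 3; 20 (3S,6E)-8-bromo-3,7-dimethylocta-1,6-dien-3-yl acetate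
Product: 21 (3S,6E,10R)-10,11-dihydroxy-3,7,11-trimethyl-9-(phenylsulfonyl)dodeca-1,6-dien-3-yl acetate (both C9 epimers)
Conditions: 8 (1.2 equiv, second half of the THF solution from step 6), 20, THF, −78 to −40 °C; then H2O
Reagents that add atoms: none
Why: SN2 C-alkylation of the α-sulfonyl carbanion as in step 7 forms C4′–C5′.

Step 18
Reactants: 21 (3S,6E,10R)-10,11-dihydroxy-3,7,11-trimethyl-9-(phenylsulfonyl)dodeca-1,6-dien-3-yl acetate
Product: 22 (3S,6E,10S)-10,11-dihydroxy-3,7,11-trimethyldodeca-1,6-dien-3-yl acetate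
Conditions: Na(Hg) (6% Na), Na2HPO4, MeOH–THF, −20 °C
Reagents that add atoms: none
Why: Reductive desulfonylation as in step 8; no stereocentre is touched.

Step 19
Reactants: 22 (3S,6E,10S)-10,11-dihydroxy-3,7,11-trimethyldodeca-1,6-dien-3-yl acetate
Product: 23 (3S,6E,10S)-11-hydroxy-3,7,11-trimethyldodeca-1,6-diene-3,10-diyl diacetate
Conditions: Ac2O (1.2 equiv), pyridine, DMAP (cat.), CH2Cl2, 0 °C
Reagents that add atoms: acetic anhydride, CC(=O)OC(C)=O
Why: Chemoselective acylation of the secondary hydroxyl; here the acetate is a temporary block that is removed in step 24.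

Step 20
Reactants: 23 (3S,6E,10S)-11-hydroxy-3,7,11-trimethyldodeca-1,6-diene-3,10-diyl diacetate
Product: 24 (4S,7E,11S)-4,11-diacetoxy-12-hydroxy-4,8,12-trimethyltridec-7-enal
Conditions: Rh(acac)(CO)2 (1 mol%), Xantphos, CO/H2 (1:1, 20 bar), toluene, 70 °C
Reagents that add atoms: carbon monoxide, [C-]#[O+]
Why: Linear-selective hydroformylation of the vinyl group as in step 10.

Step 21
Reactants: 24 (4S,7E,11S)-4,11-diacetoxy-12-hydroxy-4,8,12-trimethyltridec-7-enal
Product: 25 (2E,4S,7E,11S)-4,11-diacetoxy-12-hydroxy-4,8,12-trimethyltrideca-2,7-dienal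
Conditions: IBX (2.5 equiv), DMSO–toluene, 70 °C
Reagents that add atoms: none
Why: IBX α,β-dehydrogenation of the aldehyde as in step 11.

Step 22
Reactants: 25 (2E,4S,7E,11S)-4,11-diacetoxy-12-hydroxy-4,8,12-trimethyltrideca-2,7-dienal
Product: 27 (3S,5aS,6S,7S,9aS)-2,2,5a,7-tetramethyl-6-(2-oxoethyl)decahydro-1-benzoxepine-3,7-diyl diacetate, via tertiary oxepanyl radical 26 (not isolated)
Conditions: 9-mesityl-10-methylacridinium tetrafluoroborate (5 mol%), PhSSPh (20 mol%), ClCH2CH2Cl (0.01 M), 450 nm LEDs, 23 °C, no base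
Reagents that add atoms: none
Why: Proposed new method: the same radical-cation cascade as in step 12 (alkene radical cation, reversible anti-Markovnikov 7-endo C–O addition, irreversible 6-exo Giese closure of radical 26 through the trans-fused chair–chair transition state, hydrogen return from thiophenol), with the bought C3′ (S) acetoxy group again taken as the element that selects C7′ (S), hence C6′ (S) and C11′ (S), while the bought C10′ (S) centre now places its methyl axial as in every drimane-type closure; closest known reactions are acridinium-catalysed anti-Markovnikov hydroetherification and polar-radical-crossover cycloaddition.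

Step 23
Reactants: 27 (3S,5aS,6S,7S,9aS)-2,2,5a,7-tetramethyl-6-(2-oxoethyl)decahydro-1-benzoxepine-3,7-diyl diacetate
Product: 28 2-[(3S,5aS,6S,7S,9aS)-3,7-diacetoxy-2,2,5a,7-tetramethyldecahydro-1-benzoxepin-6-yl]acetic acid
Conditions: NaClO2, NaH2PO4, 2-methylbut-2-ene, t-BuOH–H2O, 0 to 23 °C
Reagents that add atoms: sodium chlorite, [Na+].[O-]Cl=O
Why: Pinnick oxidation as in step 13.

Step 24
Reactants: 28 2-[(3S,5aS,6S,7S,9aS)-3,7-diacetoxy-2,2,5a,7-tetramethyldecahydro-1-benzoxepin-6-yl]acetic acid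
Product: 29 2-[(3S,5aS,6S,7S,9aS)-7-acetoxy-3-hydroxy-2,2,5a,7-tetramethyldecahydro-1-benzoxepin-6-yl]acetic acid
Conditions: K2CO3 (2 equiv), MeOH, 0 to 23 °C; then aq. NaH2PO4
Reagents that add atoms: none
Why: Zemplén-type transesterification removes the unhindered secondary C3′ acetate far faster than the tertiary C10′ acetate flanked by two fully substituted carbons; no stereocentre is touched.

**Union**

Step 25
Reactants: 16 2-[(3S,5aS,6S,7R,9aS)-3,7-diacetoxy-2,2,5a,7-tetramethyldecahydro-1-benzoxepin-6-yl]acetic acid; 29 2-[(3S,5aS,6S,7S,9aS)-7-acetoxy-3-hydroxy-2,2,5a,7-tetramethyldecahydro-1-benzoxepin-6-yl]acetic acid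
Product: 32 CNP0169816.1 (target), via left primary alkyl radical 30 (not isolated), via right primary alkyl radical 31 (not isolated)
Conditions: 16 (2 equiv), 29 (1 equiv), KOH (10 mol%), acetone, reticulated vitreous carbon electrodes, undivided cell, rapid alternating polarity (50 ms), constant current, 23 °C
Reagents that add atoms: none
Why: Mixed Kolbe electrolysis: anodic decarboxylation gives the unstabilised primary radicals 30 and 31, which combine at the electrode to form C12–C12′; the radical carbons are CH2 so no stereocentre is affected, and the cross-product (one free OH) is separated from the two symmetrical dimers (none or two free OH) by chromatography.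

## Compound list

1 | methyl (2S)-oxirane-2-carboxylate | COC(=O)[C@@H]1CO1 | starting material
2 | 2-[(2S)-oxiran-2-yl]propan-2-ol | CC(C)(O)[C@@H]1CO1 | intermediate
3 | (2R)-3-methyl-1-(phenylsulfonyl)butane-2,3-diol | CC(C)(O)[C@@H](O)CS(=O)(=O)c1ccccc1 | intermediate
4 | (R)-(−)-linalool, (3R)-3,7-dimethylocta-1,6-dien-3-ol | C=C[C@](C)(O)CCC=C(C)C | starting material
5 | (3R)-3,7-dimethylocta-1,6-dien-3-yl acetate | C=C[C@](C)(OC(C)=O)CCC=C(C)C | intermediate
6 | (3R,6E)-8-hydroxy-3,7-dimethylocta-1,6-dien-3-yl acetate | C=C[C@](C)(OC(C)=O)CC/C=C(\C)CO | intermediate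
7 | (3R,6E)-8-bromo-3,7-dimethylocta-1,6-dien-3-yl acetate | C=C[C@](C)(OC(C)=O)CC/C=C(\C)CBr | intermediate
8 | trilithium salt (O,O,C-trianion) of 3 | [Li+].[Li+].[Li+].CC(C)([O-])[C@@H]([O-])[CH-]S(=O)(=O)c1ccccc1 | intermediate
9 | (3R,6E,10R)-10,11-dihydroxy-3,7,11-trimethyl-9-(phenylsulfonyl)dodeca-1,6-dien-3-yl acetate (both C9 epimers) | C=C[C@](C)(OC(C)=O)CC/C=C(\C)CC([C@H](O)C(C)(C)O)S(=O)(=O)c1ccccc1 | intermediate
10 | (3R,6E,10S)-10,11-dihydroxy-3,7,11-trimethyldodeca-1,6-dien-3-yl acetate | C=C[C@](C)(OC(C)=O)CC/C=C(\C)CC[C@H](O)C(C)(C)O | intermediate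
11 | (3R,6E,10S)-11-hydroxy-3,7,11-trimethyldodeca-1,6-diene-3,10-diyl diacetate | C=C[C@](C)(OC(C)=O)CC/C=C(\C)CC[C@H](OC(C)=O)C(C)(C)O | intermediate
12 | (4R,7E,11S)-4,11-diacetoxy-12-hydroxy-4,8,12-trimethyltridec-7-enal | O=CCC[C@](C)(OC(C)=O)CC/C=C(\C)CC[C@H](OC(C)=O)C(C)(C)O | intermediate
13 | (2E,4R,7E,11S)-4,11-diacetoxy-12-hydroxy-4,8,12-trimethyltrideca-2,7-dienal | O=C/C=C/[C@](C)(OC(C)=O)CC/C=C(\C)CC[C@H](OC(C)=O)C(C)(C)O | intermediate
14 | (2S,6S)-6-acetoxy-2-[(3R,4E)-3-acetoxy-3-methyl-6-oxohex-4-en-1-yl]-3,7,7-trimethyloxepan-3-yl radical | CC(=O)O[C@H]1CC[C](C)[C@H](CC[C@@](C)(OC(C)=O)/C=C/C=O)OC1(C)C | intermediate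
15 | (3S,5aS,6S,7R,9aS)-2,2,5a,7-tetramethyl-6-(2-oxoethyl)decahydro-1-benzoxepine-3,7-diyl diacetate | CC(=O)O[C@H]1CC[C@]2(C)[C@H](CC[C@@](C)(OC(C)=O)[C@H]2CC=O)OC1(C)C | intermediate
16 | 2-[(3S,5aS,6S,7R,9aS)-3,7-diacetoxy-2,2,5a,7-tetramethyldecahydro-1-benzoxepin-6-yl]acetic acid | CC(=O)O[C@H]1CC[C@]2(C)[C@H](CC[C@@](C)(OC(C)=O)[C@H]2CC(=O)O)OC1(C)C | intermediate
17 | (S)-(+)-linalool, (3S)-3,7-dimethylocta-1,6-dien-3-ol | C=C[C@@](C)(O)CCC=C(C)C | starting material
18 | (3S)-3,7-dimethylocta-1,6-dien-3-yl acetate | C=C[C@@](C)(OC(C)=O)CCC=C(C)C | intermediate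
19 | (3S,6E)-8-hydroxy-3,7-dimethylocta-1,6-dien-3-yl acetate | C=C[C@@](C)(OC(C)=O)CC/C=C(\C)CO | intermediate
20 | (3S,6E)-8-bromo-3,7-dimethylocta-1,6-dien-3-yl acetate | C=C[C@@](C)(OC(C)=O)CC/C=C(\C)CBr | intermediate
21 | (3S,6E,10R)-10,11-dihydroxy-3,7,11-trimethyl-9-(phenylsulfonyl)dodeca-1,6-dien-3-yl acetate (both C9 epimers) | C=C[C@@](C)(OC(C)=O)CC/C=C(\C)CC([C@H](O)C(C)(C)O)S(=O)(=O)c1ccccc1 | intermediate
22 | (3S,6E,10S)-10,11-dihydroxy-3,7,11-trimethyldodeca-1,6-dien-3-yl acetate | C=C[C@@](C)(OC(C)=O)CC/C=C(\C)CC[C@H](O)C(C)(C)O | intermediate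
23 | (3S,6E,10S)-11-hydroxy-3,7,11-trimethyldodeca-1,6-diene-3,10-diyl diacetate | C=C[C@@](C)(OC(C)=O)CC/C=C(\C)CC[C@H](OC(C)=O)C(C)(C)O | intermediate
24 | (4S,7E,11S)-4,11-diacetoxy-12-hydroxy-4,8,12-trimethyltridec-7-enal | O=CCC[C@@](C)(OC(C)=O)CC/C=C(\C)CC[C@H](OC(C)=O)C(C)(C)O | intermediate
25 | (2E,4S,7E,11S)-4,11-diacetoxy-12-hydroxy-4,8,12-trimethyltrideca-2,7-dienal | O=C/C=C/[C@@](C)(OC(C)=O)CC/C=C(\C)CC[C@H](OC(C)=O)C(C)(C)O | intermediate
26 | (2S,6S)-6-acetoxy-2-[(3S,4E)-3-acetoxy-3-methyl-6-oxohex-4-en-1-yl]-3,7,7-trimethyloxepan-3-yl radical | CC(=O)O[C@H]1CC[C](C)[C@H](CC[C@](C)(OC(C)=O)/C=C/C=O)OC1(C)C | intermediate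
27 | (3S,5aS,6S,7S,9aS)-2,2,5a,7-tetramethyl-6-(2-oxoethyl)decahydro-1-benzoxepine-3,7-diyl diacetate | CC(=O)O[C@H]1CC[C@]2(C)[C@H](CC[C@](C)(OC(C)=O)[C@H]2CC=O)OC1(C)C | intermediate
28 | 2-[(3S,5aS,6S,7S,9aS)-3,7-diacetoxy-2,2,5a,7-tetramethyldecahydro-1-benzoxepin-6-yl]acetic acid | CC(=O)O[C@H]1CC[C@]2(C)[C@H](CC[C@](C)(OC(C)=O)[C@H]2CC(=O)O)OC1(C)C | intermediate
29 | 2-[(3S,5aS,6S,7S,9aS)-7-acetoxy-3-hydroxy-2,2,5a,7-tetramethyldecahydro-1-benzoxepin-6-yl]acetic acid | O[C@H]1CC[C@]2(C)[C@H](CC[C@](C)(OC(C)=O)[C@H]2CC(=O)O)OC1(C)C | intermediate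
30 | [(3S,5aS,6S,7R,9aS)-3,7-diacetoxy-2,2,5a,7-tetramethyldecahydro-1-benzoxepin-6-yl]methyl radical | CC(=O)O[C@H]1CC[C@]2(C)[C@H](CC[C@@](C)(OC(C)=O)[C@H]2[CH2])OC1(C)C | intermediate
31 | [(3S,5aS,6S,7S,9aS)-7-acetoxy-3-hydroxy-2,2,5a,7-tetramethyldecahydro-1-benzoxepin-6-yl]methyl radical | O[C@H]1CC[C@]2(C)[C@H](CC[C@](C)(OC(C)=O)[C@H]2[CH2])OC1(C)C | intermediate
32 | CNP0169816.1 | CC(=O)O[C@H]1CC[C@]2(C)[C@H](CC[C@@](C)(OC(C)=O)[C@H]2CC[C@H]2[C@]3(C)CC[C@H](O)C(C)(C)O[C@H]3CC[C@]2(C)OC(C)=O)OC1(C)C | target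

## Step count and risks

Total step count: 25. Longest linear sequence: 12 steps (17 to 32, steps 14–25; equally 1 to 32 through steps 1, 2, 6 and 17–25).

**Risk 1: step 12 (and its twin, step 22), the proposed cascade.** It can fail by early hydrogen-atom quench of radical 14 or 26, by Markovnikov 6-exo ether closure, or by weak or even reversed induction at C7 from the remote C3 acetate. Step 22 is the more exposed, because the productive chair carries the C10′ methyl axial. A wrong C7 series would be a separable diastereomer of 15 or 27. The fallback runs the two ring closures separately with known reaction classes. Setting out from 13, acridinium/cobaloxime dual photocatalysis [9-mesityl-10-methylacridinium tetrafluoroborate, Co(dmgH)2(py)Cl, MeCN, 450 nm; dehydrogenative anti-Markovnikov alkene alkoxylation] closes only the oxepane and ends the C6 radical as an alkene. This gives (2E,4R)-4-acetoxy-6-[(2S,6S)-6-acetoxy-7,7-dimethyl-3-methylideneoxepan-2-yl]-4-methylhex-2-enal F5 (an endocyclic alkene isomer would converge). An iron-hydride hydrogen-atom-transfer Giese cyclisation [Fe(acac)3, PhSiH3, EtOH, 60 °C] then regenerates the tertiary C6 radical from the alkene and closes the cyclohexane, coming back to the route at 15. In the twin series, 25 is taken the same way through (2E,4S)-4-acetoxy-6-[(2S,6S)-6-acetoxy-7,7-dimethyl-3-methylideneoxepan-2-yl]-4-methylhex-2-enal F6 and comes back at 27. This fallback does not by itself improve the C7 induction.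

**Risk 2: step 25, the mixed Kolbe coupling.** It is statistical, and the acetates must survive the basic catholyte. The fallback is a cross-selective union. Setting out from 16, silver-catalysed decarboxylative bromination [Ag(phen)2OTf (cat.), dibromoisocyanuric acid, ClCH2CH2Cl, 23 °C] gives (3S,5aS,6S,7R,9aS)-6-(bromomethyl)-2,2,5a,7-tetramethyldecahydro-1-benzoxepine-3,7-diyl diacetate F7. Nickel/iridium metallaphotoredox decarboxylative sp3–sp3 coupling of F7 with acid 29 [NiCl2·glyme, 4,4′-dimethoxy-2,2′-bipyridine, Ir[dF(CF3)ppy]2(dtbbpy)PF6, Cs2CO3, MeCN–H2O, blue LEDs] comes back to the route at 32.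

**Risk 3: step 7 (and its twin, step 17), the trianion alkylation.** The polyanion 8 may attack the tertiary acetate or alkylate sluggishly. The fallback reverses the polarity and needs no trilithium salt. Setting out from 7, PhSO2Na in DMF gives (3R,6E)-3,7-dimethyl-8-(phenylsulfonyl)octa-1,6-dien-3-yl acetate F1. Its lithium anion [LiN(SiMe3)2, THF, −78 °C] opens epoxide 2 (as its lithium alkoxide, BF3·OEt2) at CH2 to give (3R,6E,10S)-10,11-dihydroxy-3,7,11-trimethyl-8-(phenylsulfonyl)dodeca-1,6-dien-3-yl acetate F2. Na(Hg)/Na2HPO4 in MeOH removes the sulfonyl group and the route is rejoined at 10. In the twin series, 20 gives (3S,6E)-3,7-dimethyl-8-(phenylsulfonyl)octa-1,6-dien-3-yl acetate F3, then (3S,6E,10S)-10,11-dihydroxy-3,7,11-trimethyl-8-(phenylsulfonyl)dodeca-1,6-dien-3-yl acetate F4, and comes back at 22.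

## Further compounds

F1 | step 7 | (3R,6E)-3,7-dimethyl-8-(phenylsulfonyl)octa-1,6-dien-3-yl acetate | C=C[C@](C)(OC(C)=O)CC/C=C(\C)CS(=O)(=O)c1ccccc1
F2 | step 7 | (3R,6E,10S)-10,11-dihydroxy-3,7,11-trimethyl-8-(phenylsulfonyl)dodeca-1,6-dien-3-yl acetate | C=C[C@](C)(OC(C)=O)CC/C=C(\C)C(C[C@H](O)C(C)(C)O)S(=O)(=O)c1ccccc1
F3 | step 17 | (3S,6E)-3,7-dimethyl-8-(phenylsulfonyl)octa-1,6-dien-3-yl acetate | C=C[C@@](C)(OC(C)=O)CC/C=C(\C)CS(=O)(=O)c1ccccc1
F4 | step 17 | (3S,6E,10S)-10,11-dihydroxy-3,7,11-trimethyl-8-(phenylsulfonyl)dodeca-1,6-dien-3-yl acetate | C=C[C@@](C)(OC(C)=O)CC/C=C(\C)C(C[C@H](O)C(C)(C)O)S(=O)(=O)c1ccccc1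
F5 | step 12 | (2E,4R)-4-acetoxy-6-[(2S,6S)-6-acetoxy-7,7-dimethyl-3-methylideneoxepan-2-yl]-4-methylhex-2-enal | CC(=O)O[C@H]1CCC(=C)[C@H](CC[C@@](C)(OC(C)=O)/C=C/C=O)OC1(C)C
F6 | step 22 | (2E,4S)-4-acetoxy-6-[(2S,6S)-6-acetoxy-7,7-dimethyl-3-methylideneoxepan-2-yl]-4-methylhex-2-enal | CC(=O)O[C@H]1CCC(=C)[C@H](CC[C@](C)(OC(C)=O)/C=C/C=O)OC1(C)C
F7 | step 25 | (3S,5aS,6S,7R,9aS)-6-(bromomethyl)-2,2,5a,7-tetramethyldecahydro-1-benzoxepine-3,7-diyl diacetate | CC(=O)O[C@H]1CC[C@]2(C)[C@H](CC[C@@](C)(OC(C)=O)[C@H]2CBr)OC1(C)C
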